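The seven-membered ring is cut into the ring-fusion pair C-3a/C-8a and the five-carbon arc C-4 to C-8 (hydroazulene numbering). Because the C-1 oxygen sits on the same face of the cyclopentane as both seven-ring bonds at the fusion, it can act as a two-atom tether: the enol ether formed between a cyclopentane-1,3-dione and the C-1 hydroxyl of an enantiopure cyclopentenediol undergoes a crossed intramolecular (2+2) photocycloaddition across C-3a=C-8a. This single operation forges C-8–C-8a and C-3a–C-4, the cis fusion and the methyl-bearing quaternary centre; retro-aldol opening of the temporary cyclobutane (de Mayo) then unveils the cycloheptane and the C-1 hydroxyl.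

Key step: step 7

Remark: hydroazulene numbering of the target is used throughout (C-1 angelate, C-3 tertiary carbinol, C-3a/C-8a ring fusion, C-4 trimethoxybenzoate, C-6 methyl, C-6=C-7 alkene).
Remark: 3-chlorocyclopent-2-en-1-one (6) is assumed to be a catalogue compound.
Remark: compounds 8, 9, 10, 12, 13 and 15 are carried as mixtures of epimers at the methyl-bearing carbon (C-6), which converge when this carbon becomes sp2 in 16.

Step 1
Reactants: 1 (S)-4-[(tert-butyldimethylsilyl)oxy]cyclopent-2-en-1-one
Product: 2 tert-butyl(dimethyl){[(1S,2S)-2-methyl-4-(trimethylsilyloxy)cyclopent-3-en-1-yl]oxy}silane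
Conditions: MeMgBr, CuBr·SMe2 (10 mol %), TMSCl, THF, −78 °C; Et3N quench
Reagents that add atoms: methylmagnesium bromide C[Mg]Br; chlorotrimethylsilane C[Si](C)(C)Cl
Why: Copper-catalysed conjugate addition of the methyl Grignard reagent should occur anti to the silyloxy group (a temporary centre, erased in step 2), and silylation of the enolate as it forms prevents β-elimination of the silyloxy group.

Step 2
Reactants: 2 tert-butyl(dimethyl){[(1S,2S)-2-methyl-4-(trimethylsilyloxy)cyclopent-3-en-1-yl]oxy}silane
Product: 3 (S)-4-[(tert-butyldimethylsilyl)oxy]-3-methylcyclopent-2-en-1-one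
Conditions: Pd(OAc)2 (10 mol %), O2 (1 atm), DMSO, 50 °C
Reagents that add atoms: none
Why: Saegusa–Ito oxidation, in which the palladium enolate derived from the silyl enol ether undergoes β-hydride elimination at the methyl-bearing carbon, should regenerate the enone now carrying the future C-8a methyl, with dioxygen turning the catalyst over.

Step 3
Reactants: 3 (S)-4-[(tert-butyldimethylsilyl)oxy]-3-methylcyclopent-2-en-1-one
Product: 4 (1S,4S)-4-[(tert-butyldimethylsilyl)oxy]-3-methyl-1-(propan-2-yl)cyclopent-2-en-1-ol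
Conditions: iPrMgCl, LaCl3·2LiCl, THF, −20 °C; aqueous NH4Cl
Reagents that add atoms: isopropylmagnesium chloride CC(C)[Mg]Cl
Why: 1,2-Addition of the Grignard reagent, with LaCl3·2LiCl suppressing enolisation and conjugate addition, should take place anti to the silyloxy group and so set the tertiary carbinol (C-3, S) with its hydroxyl cis to the C-1 oxygen.

Step 4
Reactants: 4 (1S,4S)-4-[(tert-butyldimethylsilyl)oxy]-3-methyl-1-(propan-2-yl)cyclopent-2-en-1-ol
Product: 5 (1S,4S)-3-methyl-1-(propan-2-yl)cyclopent-2-ene-1,4-diol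
Conditions: Bu4NF, THF, 0 °C to rt
Reagents that add atoms: none
Why: Fluoride-mediated desilylation frees the secondary allylic hydroxyl without acid, which the tertiary allylic alcohol would not tolerate.

Step 5
Reactants: 5 (1S,4S)-3-methyl-1-(propan-2-yl)cyclopent-2-ene-1,4-diol; 6 3-chlorocyclopent-2-en-1-one
Product: 7 3-{[(1S,4S)-4-hydroxy-2-methyl-4-(propan-2-yl)cyclopent-2-en-1-yl]oxy}cyclopent-2-en-1-one
Conditions: NaH (1.0 equiv), THF, 0 °C; then 6, 0 °C to rt
Reagents that add atoms: none
Why: Addition–elimination (vinylic substitution) of the less hindered secondary alkoxide on the β-chloroenone should give the vinylogous ester with retention at C-1, the tertiary hydroxyl being too hindered to compete.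

Step 6
Reactants: 7 3-{[(1S,4S)-4-hydroxy-2-methyl-4-(propan-2-yl)cyclopent-2-en-1-yl]oxy}cyclopent-2-en-1-one
Product: 8 3-{[(1S,4S)-4-hydroxy-2-methyl-4-(propan-2-yl)cyclopent-2-en-1-yl]oxy}-5-methylcyclopent-2-en-1-one
Conditions: LiN(iPr)2 (2.2 equiv), THF, −78 °C; MeI, −78 to −40 °C
Reagents that add atoms: iodomethane CI
Why: Kinetic deprotonation of the vinylogous ester at its α′-methylene (Stork–Danheiser-type alkylation, the tertiary alkoxide being a spectator) followed by C-methylation installs the future C-6 methyl, whose configuration need not be controlled because the carbon becomes sp2 in step 12.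

Step 7
Reactants: 8 3-{[(1S,4S)-4-hydroxy-2-methyl-4-(propan-2-yl)cyclopent-2-en-1-yl]oxy}-5-methylcyclopent-2-en-1-one
Product: 9 crossed photoadduct, a tetracyclic cage ketone in which a cyclobutane joins C-3a, C-4, C-8 and C-8a, the ether oxygen bridges C-1 and C-4 (2-oxabicyclo[2.1.1]hexane core) and C-4 to C-8 remain a methylcyclopentanone with the carbonyl at C-7
Conditions: hν (300 nm), degassed MeCN (0.01 M), rt
Reagents that add atoms: none
Why: Excitation of the vinylogous ester gives its triplet, which bonds to the tethered alkene by a 1,5-closure (rule of five; future C-4 to C-3a, closing the oxolane ring and leaving a tertiary radical at C-8a and an α-keto radical at C-8), and after intersystem crossing the two radicals combine to close the cyclobutane, so that C-3a–C-4 and C-8–C-8a are made in one photochemical operation. The closest known reaction type is the crossed intramolecular enone–alkene (2+2) photocycloaddition of 3-(allyloxy)enones to 2-oxabicyclo[2.1.1]hexanes, the first half of a de Mayo reaction. Both new bonds must form on the face of the cyclopentene that carries the C-1 oxygen, so the existing C-1 stereocentre fixes C-3a and the quaternary C-8a and makes the later ring fusion cis, while the two further cyclobutane centres (C-4, C-8) are dictated by the cage and are erased in step 8. The selectivity needed is crossed over straight addition, secured by the two-atom O–C-1 tether (a straight adduct would contain a 2-oxabicyclo[2.2.0]hexane), and cycloaddition over Claisen rearrangement of the allyl vinyl ether, secured by working at ambient temperature. The free tertiary hydroxyl and the remote methyl group should be inert under these conditions.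

Step 8
Reactants: 9 crossed photoadduct
Product: 10 (1S,3S,3aS,8aR)-1,3-dihydroxy-6,8a-dimethyl-3-(propan-2-yl)octahydroazulene-4,7-dione (may equilibrate with its lactol bridging O-1 and C-4)
Conditions: 1 M aqueous HCl, THF, 0 °C to rt
Reagents that add atoms: water O
Why: Protonation of the C-7 carbonyl lets the ether oxygen push open the donor–acceptor cyclobutane (retro-aldol half of the de Mayo reaction), and hydrolysis of the resulting oxocarbenium ion should release the C-1 hydroxyl and the C-4 ketone within the cycloheptane, leaving the cis fusion set in step 7 untouched.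

Step 9
Reactants: 10 (1S,3S,3aS,8aR)-1,3-dihydroxy-6,8a-dimethyl-3-(propan-2-yl)octahydroazulene-4,7-dione; 11 angelic acid, (2Z)-2-methylbut-2-enoic acid
Product: 12 (1S,3S,3aS,8aR)-3-hydroxy-6,8a-dimethyl-4,7-dioxo-3-(propan-2-yl)decahydroazulen-1-yl (2Z)-2-methylbut-2-enoate
Conditions: 11, 2,4,6-trichlorobenzoyl chloride, Et3N, toluene, rt; then 10, DMAP, rt to 60 °C
Reagents that add atoms: none
Why: Yamaguchi esterification through the mixed 2,4,6-trichlorobenzoic anhydride should acylate the secondary C-1 hydroxyl (the tertiary C-3 hydroxyl does not react) under conditions chosen to keep the Z geometry of the angeloyl group.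

Step 10
Reactants: 12 (1S,3S,3aS,8aR)-3-hydroxy-6,8a-dimethyl-4,7-dioxo-3-(propan-2-yl)decahydroazulen-1-yl (2Z)-2-methylbut-2-enoate
Product: 13 (1S,3S,3aR,4R,8aR)-3,4-dihydroxy-6,8a-dimethyl-7-oxo-3-(propan-2-yl)decahydroazulen-1-yl (2Z)-2-methylbut-2-enoate
Conditions: Me4NBH(OAc)3, MeCN/AcOH (1:1), −20 °C to rt
Reagents that add atoms: none
Why: In this Evans–Saksena reduction the borohydride exchanges an acetate for the tertiary C-3 hydroxyl and delivers hydride intramolecularly to the neighbouring C-4 ketone from the concave face on which O-3 lies, which should place the new hydroxyl on the convex face (4R) and leave the isolated C-7 ketone untouched.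

Step 11
Reactants: 13 (1S,3S,3aR,4R,8aR)-3,4-dihydroxy-6,8a-dimethyl-7-oxo-3-(propan-2-yl)decahydroazulen-1-yl (2Z)-2-methylbut-2-enoate; 14 3,4,5-trimethoxybenzoyl chloride
Product: 15 (1S,3S,3aR,4R,8aR)-3-hydroxy-6,8a-dimethyl-1-{[(2Z)-2-methylbut-2-enoyl]oxy}-7-oxo-3-(propan-2-yl)decahydroazulen-4-yl 3,4,5-trimethoxybenzoate
Conditions: 14, DMAP, Et3N, CH2Cl2, 0 °C to rt
Reagents that add atoms: none
Why: DMAP-catalysed acyl transfer should esterify the secondary C-4 hydroxyl with retention, the tertiary C-3 hydroxyl being unreactive.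

Step 12
Reactants: 15 (1S,3S,3aR,4R,8aR)-3-hydroxy-6,8a-dimethyl-1-{[(2Z)-2-methylbut-2-enoyl]oxy}-7-oxo-3-(propan-2-yl)decahydroazulen-4-yl 3,4,5-trimethoxybenzoate
Product: 16 (1S,3S,3aR,4R,8aR)-3-hydroxy-6,8a-dimethyl-1-{[(2Z)-2-methylbut-2-enoyl]oxy}-7-oxo-3-(propan-2-yl)-1,2,3,3a,4,7,8,8a-octahydroazulen-4-yl 3,4,5-trimethoxybenzoate
Conditions: IBX, 4-methoxypyridine N-oxide, DMSO, rt to 50 °C
Reagents that add atoms: none
Why: IBX-mediated α,β-dehydrogenation of the C-7 ketone can only proceed toward C-6/C-5 because C-8a is quaternary, which should give the 6-methyl enone and remove the uncontrolled C-6 stereocentre.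

Step 13
Reactants: 16 (1S,3S,3aR,4R,8aR)-3-hydroxy-6,8a-dimethyl-1-{[(2Z)-2-methylbut-2-enoyl]oxy}-7-oxo-3-(propan-2-yl)-1,2,3,3a,4,7,8,8a-octahydroazulen-4-yl 3,4,5-trimethoxybenzoate
Product: 17 the 7-(4-methylbenzenesulfonyl)hydrazone of 16
Conditions: TsNHNH2, AcOH (cat.), EtOH, 50 °C
Reagents that add atoms: 4-methylbenzenesulfonohydrazide NNS(=O)(=O)c1ccc(C)cc1
Why: Acid-catalysed condensation at the carbonyl should give the tosylhydrazone, conjugate addition being disfavoured at the hindered β-carbon next to the C-4 ester.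

Step 14
Reactants: 17 the 7-(4-methylbenzenesulfonyl)hydrazone of 16
Product: 18 (1S,3S,3aR,4R,8aR)-3-hydroxy-6,8a-dimethyl-1-{[(2Z)-2-methylbut-2-enoyl]oxy}-3-(propan-2-yl)-1,2,3,3a,4,5,8,8a-octahydroazulen-4-yl 3,4,5-trimethoxybenzoate (CNP0112256.1)
Conditions: catecholborane, CHCl3, 0 °C; then NaOAc·3H2O, 60 °C
Reagents that add atoms: none
Why: 1,2-Reduction of the unsaturated tosylhydrazone by catecholborane and acetate-induced loss of sulfinate give an allylic diazene whose retro-ene loss of dinitrogen transfers hydrogen to C-5 and moves the double bond to C-6=C-7 (alkene-transposing hydrazone reduction), which should complete the target without touching the esters or the stereocentres.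

Compound list
1 | (S)-4-[(tert-butyldimethylsilyl)oxy]cyclopent-2-en-1-one | CC(C)(C)[Si](C)(C)O[C@H]1CC(=O)C=C1 | starting material
2 | tert-butyl(dimethyl){[(1S,2S)-2-methyl-4-(trimethylsilyloxy)cyclopent-3-en-1-yl]oxy}silane | CC(C)(C)[Si](C)(C)O[C@H]1CC(O[Si](C)(C)C)=C[C@@H]1C | intermediate
3 | (S)-4-[(tert-butyldimethylsilyl)oxy]-3-methylcyclopent-2-en-1-one | CC(C)(C)[Si](C)(C)O[C@H]1CC(=O)C=C1C | intermediate
4 | (1S,4S)-4-[(tert-butyldimethylsilyl)oxy]-3-methyl-1-(propan-2-yl)cyclopent-2-en-1-ol | CC(C)(C)[Si](C)(C)O[C@H]1C[C@](O)(C(C)C)C=C1C | intermediate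
5 | (1S,4S)-3-methyl-1-(propan-2-yl)cyclopent-2-ene-1,4-diol (cis-diol) | O[C@H]1C[C@](O)(C(C)C)C=C1C | intermediate
6 | 3-chlorocyclopent-2-en-1-one | O=C1C=C(Cl)CC1 | starting material
7 | 3-{[(1S,4S)-4-hydroxy-2-methyl-4-(propan-2-yl)cyclopent-2-en-1-yl]oxy}cyclopent-2-en-1-one | O=C1CCC(O[C@H]2C[C@](O)(C(C)C)C=C2C)=C1 | intermediate
8 | 3-{[(1S,4S)-4-hydroxy-2-methyl-4-(propan-2-yl)cyclopent-2-en-1-yl]oxy}-5-methylcyclopent-2-en-1-one (both epimers at the methyl-bearing carbon) | O=C1C(C)CC(O[C@H]2C[C@](O)(C(C)C)C=C2C)=C1 | intermediate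
9 | crossed photoadduct (cage ketone; cyclobutane through C-3a, C-4, C-8, C-8a; ether oxygen bridging C-1 and C-4) | O1[C@H]2C[C@](O)(C(C)C)[C@H]3[C@@]14CC(C)C(=O)[C@@H]4[C@@]23C | intermediate
10 | (1S,3S,3aS,8aR)-1,3-dihydroxy-6,8a-dimethyl-3-(propan-2-yl)octahydroazulene-4,7-dione (open form) | O[C@H]1C[C@](O)(C(C)C)[C@H]2C(=O)CC(C)C(=O)C[C@@]12C | intermediate
11 | angelic acid, (2Z)-2-methylbut-2-enoic acid | C/C=C(/C)C(=O)O | starting material
12 | (1S,3S,3aS,8aR)-3-hydroxy-6,8a-dimethyl-4,7-dioxo-3-(propan-2-yl)decahydroazulen-1-yl (2Z)-2-methylbut-2-enoate | C/C=C(/C)C(=O)O[C@H]1C[C@](O)(C(C)C)[C@H]2C(=O)CC(C)C(=O)C[C@@]12C | intermediate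
13 | (1S,3S,3aR,4R,8aR)-3,4-dihydroxy-6,8a-dimethyl-7-oxo-3-(propan-2-yl)decahydroazulen-1-yl (2Z)-2-methylbut-2-enoate | C/C=C(/C)C(=O)O[C@H]1C[C@](O)(C(C)C)[C@H]2[C@H](O)CC(C)C(=O)C[C@@]12C | intermediate
14 | 3,4,5-trimethoxybenzoyl chloride | COc1cc(cc(OC)c1OC)C(=O)Cl | starting material
15 | (1S,3S,3aR,4R,8aR)-3-hydroxy-6,8a-dimethyl-1-{[(2Z)-2-methylbut-2-enoyl]oxy}-7-oxo-3-(propan-2-yl)decahydroazulen-4-yl 3,4,5-trimethoxybenzoate | C/C=C(/C)C(=O)O[C@H]1C[C@](O)(C(C)C)[C@H]2[C@H](OC(=O)c3cc(OC)c(OC)c(OC)c3)CC(C)C(=O)C[C@@]12C | intermediate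
16 | (1S,3S,3aR,4R,8aR)-3-hydroxy-6,8a-dimethyl-1-{[(2Z)-2-methylbut-2-enoyl]oxy}-7-oxo-3-(propan-2-yl)-1,2,3,3a,4,7,8,8a-octahydroazulen-4-yl 3,4,5-trimethoxybenzoate | C/C=C(/C)C(=O)O[C@H]1C[C@](O)(C(C)C)[C@H]2[C@H](OC(=O)c3cc(OC)c(OC)c(OC)c3)C=C(C)C(=O)C[C@@]12C | intermediate
17 | 7-(4-methylbenzenesulfonyl)hydrazone of 16 | C/C=C(/C)C(=O)O[C@H]1C[C@](O)(C(C)C)[C@H]2[C@H](OC(=O)c3cc(OC)c(OC)c(OC)c3)C=C(C)C(=NNS(=O)(=O)c3ccc(C)cc3)C[C@@]12C | intermediate
18 | (1S,3S,3aR,4R,8aR)-3-hydroxy-6,8a-dimethyl-1-{[(2Z)-2-methylbut-2-enoyl]oxy}-3-(propan-2-yl)-1,2,3,3a,4,5,8,8a-octahydroazulen-4-yl 3,4,5-trimethoxybenzoate | C/C=C(/C)C(=O)O[C@H]1C[C@](O)(C(C)C)[C@H]2[C@H](OC(=O)c3cc(OC)c(OC)c(OC)c3)CC(C)=CC[C@@]12C | target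

Total step count: 14. Longest linear sequence: 14 steps (1 to 18).

Steps most likely to fail

Step 7. The biradical formed after the first bond may revert or transfer hydrogen instead of closing the strained cage, so that the cycloaddition stalls. The fallback moves the tether to the tertiary C-3 oxygen through silicon, so that a straight cycloaddition closes an unstrained six-membered ring. It sets out from 4: silylation of the tertiary hydroxyl with iPr2Si(OTf)2 and 2,6-lutidine, then addition of cyclopentane-1,3-dione and Et3N, would give the mixed diisopropylsilylene diether F1. Irradiation (300 nm, MeCN) would give the straight photoadduct F2, in which the silyloxy-bearing carbon bonds to C-3a and its neighbour to C-8a on the face of O-3. Kinetic methylation (LiN(iPr)2, MeI, THF, −78 °C) at the only readily enolisable methylene would give the methylated photoadduct F3. HF·pyridine in MeCN would then remove both silicon groups, and the freed cyclobutanol would open by retro-aldol reaction to 10, where the route is rejoined.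

Step 10. Hydride may be delivered with poor facial selectivity if the tertiary hydroxyl exchanges onto boron slowly and external attack on the convex face competes. The fallback accepts convex-face attack and corrects the centre during esterification. It sets out from 12: chelation-controlled reduction (Et2BOMe, NaBH4, THF/MeOH, −78 °C; Narasaka–Prasad) should activate only the C-4 ketone and give the C-4 epimer of 13 F4. Mitsunobu esterification (PPh3, DIAD, 3,4,5-trimethoxybenzoic acid, toluene) with inversion at C-4 would then give 15 directly, where the route is rejoined.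

Step 9. The angeloyl unit may isomerise to the tigloyl unit, or acylation may remain incomplete, under the forcing conditions the neopentyl C-1 hydroxyl requires. The fallback builds the Z-alkene after the acylation. It sets out from 10: esterification with 2-[bis(2,2,2-trifluoroethoxy)phosphoryl]propanoic acid (DCC, DMAP, CH2Cl2) would give the phosphonopropanoate F5. Still–Gennari olefination with acetaldehyde (KN(SiMe3)2, 18-crown-6, THF, −78 °C; one equivalent of base, so that only the phosphonate is deprotonated) should then give 12 with Z selectivity, where the route is rejoined.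

Further compounds
F1 | step 7 | mixed diisopropylsilylene diether of the tertiary hydroxyl of 4 and the enol of cyclopentane-1,3-dione | CC(C)(C)[Si](C)(C)O[C@H]1C[C@](O[Si](C(C)C)(C(C)C)OC2=CC(=O)CC2)(C(C)C)C=C1C
F2 | step 7 | straight photoadduct of F1 (cyclobutane through C-3a, C-4, C-8, C-8a; siladioxane ring through O-3 and the C-4 oxygen) | CC(C)(C)[Si](C)(C)O[C@H]1C[C@](O[Si](C(C)C)(C(C)C)O3)(C(C)C)[C@H]2[C@@]34CCC(=O)[C@@H]4[C@@]12C
F3 | step 7 | C-6-methylated photoadduct from F2 | CC(C)(C)[Si](C)(C)O[C@H]1C[C@](O[Si](C(C)C)(C(C)C)O3)(C(C)C)[C@H]2[C@@]34CC(C)C(=O)[C@@H]4[C@@]12C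
F4 | step 10 | (1S,3S,3aR,4S,8aR)-3,4-dihydroxy-6,8a-dimethyl-7-oxo-3-(propan-2-yl)decahydroazulen-1-yl (2Z)-2-methylbut-2-enoate (C-4 epimer of 13) | C/C=C(/C)C(=O)O[C@H]1C[C@](O)(C(C)C)[C@H]2[C@@H](O)CC(C)C(=O)C[C@@]12C
F5 | step 9 | (1S,3S,3aS,8aR)-3-hydroxy-6,8a-dimethyl-4,7-dioxo-3-(propan-2-yl)decahydroazulen-1-yl 2-[bis(2,2,2-trifluoroethoxy)phosphoryl]propanoate | CC(P(=O)(OCC(F)(F)F)OCC(F)(F)F)C(=O)O[C@H]1C[C@](O)(C(C)C)[C@H]2C(=O)CC(C)C(=O)C[C@@]12C
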